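1. In the north-west run, substrate falls from 34.1% to 7.0% between 6.00 h and 15.0 h. We read this as first-order decay with a half-life of 3.94 h at −25 °C.

| setting | north-west | west | ash | oak |
|---|---|---|---|---|
| substrate | 0.40 M | 0.60 M | 0.80 M | 0.80 M |
| temperature | −25 °C | 5 °C |  |  |
| remark | run made earlier | run made earlier | at −20 °C throughout | at −20 °C until 12 h, from then on at 30 °C |
| time |  |  | 0.60 d | 2.5 d |

| run | time / h | target / % | substrate / % |
|---|---|---|---|
| north-west | 6.00 | 61.0 | 34.1 |
| north-west | 15.0 | 87.2 | 7.0 |
| north-west | 30.0 | 92.7 | 0.5 |
| north-west | 50.0 | 93.3 | 0 |
| west | 4.00 | 89.6 | 0 |
| west | 8.00 | 90.2 | 0.4 |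
| west | 12.0 | 89.6 | 0 |
| west | 15.0 | 89.4 | 0 |

(standard deviation of a reading: 0.5 percentage points)

- a species is counted by the substrate in it: one side product B counts as two
- the numbers in the tables scatter by 0.5 percentage points (one standard deviation)
- steps that have been proposed: substrate -> side product A; substrate -> target; substrate + target -> side product B

* the flask that ends with the higher amount of target, in percent of the substrate charged, or "neither" when 2 percentage points or less lies between them (ash / oak / neither)
* final target, as a percentage of the substrate charged, in ash
* final target, as a percentage of the substrate charged, in oak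

2. The west run reads 0% substrate at 4.00 h. Allowing two standard deviations of hidden substrate, the half-life at 5 °C is at most 0.602 h.

3. We assume that the half-life does not depend on the charge and that its logarithm runs evenly with temperature between these runs. This gives 2.88 h at −20 °C, the ceiling half-life of substrate.

4. The bench rule says that 5 half-lives finish a flask. Ash gets 5.00 ceiling half-lives in 0.60 d, so by the rule it is finished.

5. The rule stops working at the margin. Ash's residual (one minus conversion) is at most 3.13%, which is above the 2 percentage points margin. Ash and oak run alike until 12 h, and then ash stays at −20 °C up to 0.60 d while oak goes to 30 °C. We assume that, from the substrate present at the change, oak makes no more target per unit converted than ash does; on this assumption, this residual bounds what oak can gain on ash.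

6. Staying inside the margin takes 5.64 half-lives, so the ceiling must be shorter by a factor of only 1.13. The ceiling rests on a limit, so we commit to "neither".

7. The forecast gives 90.8% for ash, 91.9% for oak, and neither: “The gap is under 2 points, so neither.”

    substrate → side product A (k = 0.0150 h⁻¹, Ea = 96.0 kJ mol⁻¹)
    substrate → target (k = 0.350 h⁻¹, Ea = 77.0 kJ mol⁻¹)
    substrate + target → side product B (k = 0.0270 L mol⁻¹ h⁻¹, Ea = 59.0 kJ mol⁻¹)
    (constants at −20 °C)

Ash ends at 90.4% and oak at 90.7%, so the answer is neither, with a gap of 0.32 points. Ash ends holding 0.414% substrate, below our residual of 3.13%, and the gap is smaller than what ash holds. For oak at the change of temperature, the ceiling half-life allows 5.57% substrate; 1.04% stood there, and the change itself hardly moves oak's final target. At 0.300 d, ash still held 6.58% substrate, above the 2 points margin.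

The data were generated by integration on assumed constants, and the scatter is random.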